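## Retrosynthetic overview

The plan rests on the C2–C3–C4 segment of ring A (C1 acyl, C2 OMe, C3 prenyl, C4 OH). This is a resorcinol whose prenyl group sits between two oxygens that carry different substituents.
The 1,3-diketone is cut between the ring A carbonyl carbon and the central CH2 (aldol addition, then oxidation). Ring B arrives intact as silylated 4-hydroxyacetophenone, and both silyl ethers are removed last.
The ring A aldehyde comes from 2-prenyl-3-(triisopropylsilyloxy)phenol by phenoxide-directed formylation at C1, its only free ortho carbon, then O-methylation of the C2 oxygen.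
Ring A is the only ring built. It forms by benzannulation of cyclobutenone (supplies C2, C5, C6, C1) with the prenyl siloxyalkyne (supplies C3, C4), making bonds C2–C3, C4–C5 and C1–C2.
Cyclobutenone derives from 3-oxocyclobutanecarboxylic acid. The siloxyalkyne derives from prenyl bromide through the skipped enyne and its ynolate.

Key step: step 5

Assumption: the target is handled as the diketo tautomer that is drawn, and its enol forms count as the same compound. It has no stereocentre and no stereogenic double bond.

## Route

Step 1
Reactants: 1 3-oxocyclobutanecarboxylic acid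
Product: 2 3-bromocyclobutanone
Conditions: HgO, Br2, MgSO4, CH2Cl2, reflux
Reagents that add atoms: bromine, BrBr
Why: Cristol–Firth variant of the Hunsdiecker reaction, a radical bromodecarboxylation that replaces CO2H by Br at the secondary ring carbon and leaves the ketone untouched.

Step 2
Reactants: 2 3-bromocyclobutanone
Product: 3 cyclobut-2-en-1-one
Conditions: n-Bu3N (neat), rt, reduced pressure, product collected in a trap at −78 °C and kept as a cold toluene solution
Reagents that add atoms: none
Why: E1cB-type dehydrobromination of a β-bromo ketone by a high-boiling, non-nucleophilic amine, with the volatile enone distilled away from the base as it forms so that it should not polymerize.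

Step 3
Reactants: 4 1-bromo-3-methylbut-2-ene (prenyl bromide); 5 ethynylmagnesium bromide
Product: 6 5-methylhex-4-en-1-yne
Conditions: 5 (1.5 equiv), CuCl (5 mol %), THF, 0 °C to rt; aq NH4Cl, pentane, fractional distillation
Reagents that add atoms: none
Why: Copper-catalysed allylic substitution of an alkynyl Grignard reagent on a primary allylic bromide, in which attack at the unhindered CH2 terminus should give the linear skipped enyne and the excess of 5 should suppress double alkylation.

Step 4
Reactants: 6 5-methylhex-4-en-1-yne
Product: 9 triisopropyl(5-methylhex-4-en-1-ynyloxy)silane, via lithium acetylide 7 (not isolated), via lithium ynolate 8 (not isolated)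
Conditions: n-BuLi (1.0 equiv), THF, −78 °C; t-BuOOH/LiN(SiMe3)2 (premixed at −78 °C), −78 to 0 °C; i-Pr3SiOTf, −78 to 0 °C; Et3N-deactivated silica
Reagents that add atoms: tert-butyl hydroperoxide, CC(C)(C)OO; triisopropylsilyl trifluoromethanesulfonate, CC(C)[Si](C(C)C)(C(C)C)OS(=O)(=O)C(F)(F)F
Why: Oxidation of a lithium acetylide by lithium tert-butyl peroxide (electrophilic oxygen transfer) gives the ynolate, and the bulky silyl triflate traps it on oxygen rather than on carbon, which is the established route to triisopropylsiloxyalkynes.

Step 5
Reactants: 3 cyclobut-2-en-1-one; 9 triisopropyl(5-methylhex-4-en-1-ynyloxy)silane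
Product: 14 2-(3-methylbut-2-enyl)-3-(triisopropylsilyloxy)phenol, via vinylketene 10 (not isolated), via vinylcyclobutenone 11 (not isolated), via dienylketene 12 (not isolated), via cyclohexadienone 13 (not isolated)
Conditions: 9 (1.3 equiv), degassed toluene, 80 °C, slow addition of 3 in toluene; then 110 °C
Reagents that add atoms: none
Why: Danheiser benzannulation: at 80 °C cyclobutenone 3 opens by conrotatory four-electron cleavage of its C(=O)–CH2 bond to vinylketene 10, which adds in a [2+2] sense across the triple bond of 9 to give vinylcyclobutenone 11. A second four-electron opening gives dienylketene 12, and ring A closes by a thermal disrotatory six-electron electrocyclization (vinyl terminus onto the ketene carbon, bond C1–C2) to dienone 13, which tautomerizes irreversibly to phenol 14. The closest known reaction type is the union of cyclobutenones with trialkylsiloxyalkynes to give resorcinol monosilyl ethers. The regioselectivity needed comes from the polarization of the ynol ether, since oxygen donation makes the prenyl-bearing carbon the nucleophilic terminus, so this carbon bonds to the electrophilic ketene carbonyl carbon (C2–C3), the siloxy carbon bonds to the ketene α-carbon (C4–C5), and prenyl ends between OH and OSi(i-Pr)3. Chemoselectivity rests on the far higher ketenophilicity of the siloxyalkyne compared with the trisubstituted alkene, and the opening of 11 is reversible, so only the isomer of 12 that can cyclize is drained to product. No stereocentre remains in 14 (the one in 11 is lost on ring opening), and slow addition of 3 to an excess of 9 keeps the ketene concentration low, which should limit polymerization of 3 and O-acylation of 14.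

Step 6
Reactants: 14 2-(3-methylbut-2-enyl)-3-(triisopropylsilyloxy)phenol
Product: 17 2-hydroxy-3-(3-methylbut-2-enyl)-4-(triisopropylsilyloxy)benzaldehyde, via chloromagnesium phenoxide 15 (not isolated), via hydroxymethyl phenoxide 16 (not isolated)
Conditions: MgCl2 (anhydrous), Et3N, (CH2O)n, THF, reflux; cold 1 M HCl work-up
Reagents that add atoms: paraformaldehyde (reacts as formaldehyde), C=O
Why: Casnati–Skattebøl ortho-formylation, in which formaldehyde is delivered within the coordination sphere of magnesium phenoxide 15 to an ortho carbon only, C1 being the single free one because the other holds the prenyl group, and stage 16 is oxidized to the aldehyde by hydride transfer to a second formaldehyde.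

Step 7
Reactants: 17 2-hydroxy-3-(3-methylbut-2-enyl)-4-(triisopropylsilyloxy)benzaldehyde
Product: 18 2-methoxy-3-(3-methylbut-2-enyl)-4-(triisopropylsilyloxy)benzaldehyde
Conditions: MeOH, PPh3, DIAD, THF, 0 °C to rt
Reagents that add atoms: methanol, CO
Why: Mitsunobu etherification with methanol, which alkylates the acidic, chelated phenol under neutral conditions and so spares the aryl silyl ether that the para aldehyde has made sensitive to base.

Step 8
Reactants: 19 4-hydroxyacetophenone
Product: 20 1-[4-(triisopropylsilyloxy)phenyl]ethanone
Conditions: i-Pr3SiCl, imidazole, DMF, rt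
Reagents that add atoms: chlorotriisopropylsilane, CC(C)[Si](Cl)(C(C)C)C(C)C
Why: Imidazole-promoted silylation of a phenol, using the same silyl group as on ring A so that both can be removed in one final operation.

Step 9
Reactants: 20 1-[4-(triisopropylsilyloxy)phenyl]ethanone; 18 2-methoxy-3-(3-methylbut-2-enyl)-4-(triisopropylsilyloxy)benzaldehyde
Product: 22 3-hydroxy-3-[2-methoxy-3-(3-methylbut-2-enyl)-4-(triisopropylsilyloxy)phenyl]-1-[4-(triisopropylsilyloxy)phenyl]propan-1-one (racemic), via lithium enolate 21 (not isolated)
Conditions: LiN(SiMe3)2, THF, −78 °C; then 18, −78 °C; AcOH quench at −78 °C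
Reagents that add atoms: none
Why: Directed aldol addition of a preformed lithium enolate to a non-enolizable aromatic aldehyde, quenched cold to prevent retro-aldol and dehydration; the new carbinol stereocentre forms as a racemate and is erased in step 10.

Step 10
Reactants: 22 the racemic β-hydroxy ketone of step 9
Product: 23 1-[2-methoxy-3-(3-methylbut-2-enyl)-4-(triisopropylsilyloxy)phenyl]-3-[4-(triisopropylsilyloxy)phenyl]propane-1,3-dione
Conditions: IBX, EtOAc, 75 °C
Reagents that add atoms: none
Why: IBX oxidation of a β-hydroxy ketone to the β-diketone, a reagent known to stop at the diketone stage and to tolerate trisubstituted alkenes and silyl ethers.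

Step 11
Reactants: 23 the bis(silyl) diketone of step 10
Product: 24 1-[4-hydroxy-2-methoxy-3-(3-methylbut-2-enyl)phenyl]-3-(4-hydroxyphenyl)propane-1,3-dione (target)
Conditions: Bu4NF, AcOH, THF, 0 °C; aq NH4Cl
Reagents that add atoms: none
Why: Fluoride-mediated cleavage of both aryl silyl ethers, buffered with AcOH so that the diketone should not undergo retro-Claisen cleavage and the ortho-prenylphenol should not cyclize to a chroman.

## Compound list

1 | 3-oxocyclobutanecarboxylic acid | O=C1CC(C(=O)O)C1 | starting material
2 | 3-bromocyclobutanone | O=C1CC(Br)C1 | intermediate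
3 | cyclobut-2-en-1-one | O=C1C=CC1 | intermediate
4 | 1-bromo-3-methylbut-2-ene | CC(C)=CCBr | starting material
5 | ethynylmagnesium bromide | C#C[Mg]Br | starting material
6 | 5-methylhex-4-en-1-yne | CC(C)=CCC#C | intermediate
7 | (5-methylhex-4-en-1-ynyl)lithium | CC(C)=CCC#C[Li] | intermediate
8 | lithium 5-methylhex-4-en-1-yn-1-olate | CC(C)=CCC#CO[Li] | intermediate
9 | triisopropyl(5-methylhex-4-en-1-ynyloxy)silane | CC(C)=CCC#CO[Si](C(C)C)(C(C)C)C(C)C | intermediate
10 | buta-1,3-dien-1-one (vinylketene) | C=CC=C=O | intermediate
11 | 4-ethenyl-2-(3-methylbut-2-enyl)-3-(triisopropylsilyloxy)cyclobut-2-en-1-one (racemic) | O=C1C(CC=C(C)C)=C(O[Si](C(C)C)(C(C)C)C(C)C)C1C=C | intermediate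
12 | (3E)-2-(3-methylbut-2-enyl)-3-(triisopropylsilyloxy)hexa-1,3,5-trien-1-one (ketene carbon chain and vinyl group cis on the central C=C) | O=C=C(CC=C(C)C)/C(O[Si](C(C)C)(C(C)C)C(C)C)=C\C=C | intermediate
13 | 2-(3-methylbut-2-enyl)-3-(triisopropylsilyloxy)cyclohexa-2,4-dien-1-one | O=C1CC=CC(O[Si](C(C)C)(C(C)C)C(C)C)=C1CC=C(C)C | intermediate
14 | 2-(3-methylbut-2-enyl)-3-(triisopropylsilyloxy)phenol | Oc1cccc(O[Si](C(C)C)(C(C)C)C(C)C)c1CC=C(C)C | intermediate
15 | chloromagnesium 2-(3-methylbut-2-enyl)-3-(triisopropylsilyloxy)phenoxide | Cl[Mg]Oc1cccc(O[Si](C(C)C)(C(C)C)C(C)C)c1CC=C(C)C | intermediate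
16 | chloromagnesium 6-(hydroxymethyl)-2-(3-methylbut-2-enyl)-3-(triisopropylsilyloxy)phenoxide | Cl[Mg]Oc1c(CO)ccc(O[Si](C(C)C)(C(C)C)C(C)C)c1CC=C(C)C | intermediate
17 | 2-hydroxy-3-(3-methylbut-2-enyl)-4-(triisopropylsilyloxy)benzaldehyde | O=Cc1ccc(O[Si](C(C)C)(C(C)C)C(C)C)c(CC=C(C)C)c1O | intermediate
18 | 2-methoxy-3-(3-methylbut-2-enyl)-4-(triisopropylsilyloxy)benzaldehyde | COc1c(C=O)ccc(O[Si](C(C)C)(C(C)C)C(C)C)c1CC=C(C)C | intermediate
19 | 4-hydroxyacetophenone | CC(=O)c1ccc(O)cc1 | starting material
20 | 1-[4-(triisopropylsilyloxy)phenyl]ethanone | CC(=O)c1ccc(O[Si](C(C)C)(C(C)C)C(C)C)cc1 | intermediate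
21 | lithium 1-[4-(triisopropylsilyloxy)phenyl]ethenolate | C=C(O[Li])c1ccc(O[Si](C(C)C)(C(C)C)C(C)C)cc1 | intermediate
22 | 3-hydroxy-3-[2-methoxy-3-(3-methylbut-2-enyl)-4-(triisopropylsilyloxy)phenyl]-1-[4-(triisopropylsilyloxy)phenyl]propan-1-one (racemic) | COc1c(C(O)CC(=O)c2ccc(O[Si](C(C)C)(C(C)C)C(C)C)cc2)ccc(O[Si](C(C)C)(C(C)C)C(C)C)c1CC=C(C)C | intermediate
23 | 1-[2-methoxy-3-(3-methylbut-2-enyl)-4-(triisopropylsilyloxy)phenyl]-3-[4-(triisopropylsilyloxy)phenyl]propane-1,3-dione | COc1c(C(=O)CC(=O)c2ccc(O[Si](C(C)C)(C(C)C)C(C)C)cc2)ccc(O[Si](C(C)C)(C(C)C)C(C)C)c1CC=C(C)C | intermediate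
24 | 1-[4-hydroxy-2-methoxy-3-(3-methylbut-2-enyl)phenyl]-3-(4-hydroxyphenyl)propane-1,3-dione (CNP0308388.0) | COc1c(C(=O)CC(=O)c2ccc(O)cc2)ccc(O)c1CC=C(C)C | target

Total step count: 11
Longest linear sequence: 8 (steps 1, 2, 5, 6, 7, 9, 10, 11; the branch through steps 3 and 4 is equally long)

## Steps most likely to fail

**Risk 1, step 5.**
- Unsubstituted cyclobutenone may polymerize or react as an enone faster than it opens.
- The vinylketene may be captured by the phenol already formed, or by a second cyclobutenone, instead of by the alkyne.
- The fallback sets out from siloxyalkyne 9 and comes back at vinylketene 10, and so at phenol 14. It changes the ketene source and the mode of activation.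
- 3-Bromopropanoyl chloride is treated with excess CH2N2 (Et2O, 0 °C) to give 4-bromo-1-diazobutan-2-one F1.
- DBU (CH2Cl2, 0 °C) then eliminates HBr to give 1-diazobut-3-en-2-one F2, which is used at once in dilute solution.
- Irradiation of F2 together with 9 (254 nm, CH2Cl2, rt) triggers a photochemical Wolff rearrangement with vinyl migration. This releases 10 at room temperature in the presence of its trap.
- When nitrogen evolution ends, the solvent is changed to toluene and the mixture is heated at 80 to 110 °C to carry remaining 11 through 12 and 13 to 14.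
- This fallback also makes steps 1 and 2 unnecessary.

**Risk 2, step 4.**
- The doubly activated C3 methylene of the skipped enyne may be deprotonated in competition with the alkyne C–H. That would lead to base-induced isomerization to conjugated isomers.
- Oxygen transfer to the acetylide may be incomplete.
- The volatility of 6 makes exact stoichiometry hard to hold.
- The fallback sets out from prenyl bromide 4 and comes back at ynolate 8, avoiding 6 and 7, so it also answers trouble in step 3.
- Bromide 4 is used to alkylate ethyl acetate (LiN(i-Pr)2, THF, −78 °C) to give ethyl 5-methylhex-4-enoate F3.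
- Two rounds of enolization (LiN(i-Pr)2, −78 °C) and bromination follow. The bromine source is BrCF2CF2Br, which reacts with carbanions but not with the alkene. These rounds give ethyl 2-bromo-5-methylhex-4-enoate F4 and then ethyl 2,2-dibromo-5-methylhex-4-enoate F5.
- Treating F5 with t-BuLi (4 equiv, THF, −78 to 0 °C) causes double lithium–bromine exchange and loss of ethoxide. This is the known reductive route from α,α-dibromo esters to ynolates, and it gives 8.
- Ynolate 8 is silylated with i-Pr3SiOTf as in step 4 to give 9.

**Risk 3, step 6.**
- Formylation of the hindered magnesium phenoxide may stall.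
- The hydroxymethyl stage may condense with unreacted phenoxide.
- Long heating with amine may erode the silyl ether.
- The fallback sets out from phenol 14 and comes back at aldehyde 18, bypassing 17 and thus step 7 as well. It replaces phenoxide-directed formylation by methoxy-directed metalation.
- Phenol 14 is methylated first (MeI, K2CO3, acetone, reflux), while the aryl silyl ether is not yet activated by a para carbonyl. This gives [3-methoxy-2-(3-methylbut-2-enyl)phenoxy]triisopropylsilane F6.
- Directed ortho-lithiation (n-BuLi, TMEDA, Et2O, 0 °C) should take place next to the methoxy group, because the bulky siloxy group coordinates poorly and shields its own ortho position. This gives [2-methoxy-3-(3-methylbut-2-enyl)-4-(triisopropylsilyloxy)phenyl]lithium F7.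
- Quenching F7 with DMF gives 18.

## Further compounds

F1 | step 5 | 4-bromo-1-diazobutan-2-one | BrCCC(=O)C=[N+]=[N-]
F2 | step 5 | 1-diazobut-3-en-2-one | C=CC(=O)C=[N+]=[N-]
F3 | step 4 | ethyl 5-methylhex-4-enoate | CCOC(=O)CCC=C(C)C
F4 | step 4 | ethyl 2-bromo-5-methylhex-4-enoate (racemic) | CCOC(=O)C(Br)CC=C(C)C
F5 | step 4 | ethyl 2,2-dibromo-5-methylhex-4-enoate | CCOC(=O)C(Br)(Br)CC=C(C)C
F6 | step 6 | [3-methoxy-2-(3-methylbut-2-enyl)phenoxy]triisopropylsilane | COc1cccc(O[Si](C(C)C)(C(C)C)C(C)C)c1CC=C(C)C
F7 | step 6 | [2-methoxy-3-(3-methylbut-2-enyl)-4-(triisopropylsilyloxy)phenyl]lithium | COc1c([Li])ccc(O[Si](C(C)C)(C(C)C)C(C)C)c1CC=C(C)C
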